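In a one-step world the whole pre-initiator charge is living end at once, and free monomer falls by 36.2% in the run; this flask has to wait for release.

free monomer 0.10 M; pre-initiator 1.0 mM; time 15 min

    free monomer + initiator → living end + monomer in chains (k1 = 0.25 M⁻¹ s⁻¹)
    free monomer + living end → monomer in chains + living end, rate k2*[living end]*[free monomer] (k2 = 0.50 M⁻¹ s⁻¹)
    initiator → spent initiator A (k3 = 3.3 × 10⁻⁷ s⁻¹)
    initiator + monomer in chains → spent initiator B (k4 = 0.0017 M⁻¹ s⁻¹)
    pre-initiator → initiator (k5 = 6.7 × 10⁻⁴ s⁻¹)

- the average divides the monomer in chains by the number of chains begun, living and dead together
- run time (flask): 15 min

- average number of monomer units in a chain (chains begun, living or dead) at 15 min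
- part of the free monomer that has reacted at 15 min

I compare rates first. In this flask release is the rate-limiting step of chain birth: pre-initiator's half-life of 17 min is longer than the 0.46 min of initiator in initiation with free monomer as charged. The two losses to spent initiator run far slower than initiation, so I drop them.

By the end a fraction 45.3% of the pre-initiator charge is released. The released fraction, integrated over time and multiplied by the growth constant and the charge, gives 0.112, the exposure: the exponent of monomer decay if every released unit grows at full speed.

Initiation is slower per unit than growth, so the exposure overstates the loss, and conversion stays below 10.6%.

For the floor, I take the initiator level at which feed balances initiation: with both charges untouched it is 2.68% of the pre-initiator charge. That level drifts down, because the feed decays faster than free monomer can, and initiator, which starts from nothing, stays under it. Holding that ceiling of initiator through the run gives at least 10.1%. Dividing by chains begun brackets the length between 22.2 and 24.9 units.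

The forecast says 23.3 units and 10.2%, inside my bracket, on this ground: “Initiation is much faster than the release from pre-initiator”.

This flask gives 10.2% and 23.4 units per chain, inside the bracket. Initiator in this flask ends at 1.67% of the pre-initiator charge, under the ceiling. The neighbour flask with 0.040 M of free monomer has the same exposure, 0.112, as that charge stands nowhere in it, so its top stays 10.6%. Its ceiling rises to 6.70%, which lowers its floor to 9.24%. That neighbour flask gives 9.65%.

The numbers of this flask were set for the occasion; the run is a simulation.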